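**Retrosynthetic overview**
1. The δ-lactone and the C11=C12 alkene come last. The C17 acid closes on C9 of a Δ9(11) cyclopentene by selenolactonisation, and selenoxide elimination follows.
2. Ring C is made by forming the C8–C14 bond. The C8–C9–C11–C12–C14 pentadienyl cation (a C8 cation closing on C14) undergoes conrotatory 4π closure and gives the five-membered ring directly. The allyl cation that remains is quenched by hydride at C12.
3. The C11–C12 bond comes from a CrCl2/NiCl2 coupling of a tricyclic aldehyde with an enol triflate. The triflate is made from methyl acetoacetate and methyl propiolate and carries C12–C14, C17, CO2Me and =CH2.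
4. Rings A and B form in one step by an epoxide-opened radical polyene cyclisation. It runs through a butenolide that already holds C19 and O6. C6 steers C5 and C10, and the (S)-epoxide places the C3 oxygen axial.
5. The polyene comes from (S)-epichlorohydrin, isopropenylMgBr, PhSCH2CO2H, homoprenyl bromide and acrolein acetal. Ring order: γ-lactone, A, B, C, δ-lactone.

Assumption: andrastin-type numbering is used (C19 = γ-lactone C=O on C10, C17 = δ-lactone C=O, C13 bears =CH2, C14 bears CO2Me; target = 3S,5R,6S,8R,9S,10S,14S), and the biogenesis is taken as epoxy-polyene cyclisation (rings A, B), closure of the C8 cation on C14 (ring C, later contracted), then closure of the C17 acid on C9.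

**Route**

Step 1
Reactants: 1 5-bromo-2-methylpent-2-ene
Product: 2 (S)-3-(2-bromoethyl)-2,2-dimethyloxirane
Conditions: ent-Shi ketone (L-fructose-derived, from L-sorbose, 30 mol %), Oxone (KHSO5), K2CO3, Bu4NHSO4, MeCN–dimethoxymethane/aq. buffer pH 10.5, 0 °C
Reagents that add atoms: potassium peroxymonosulfate, [K+].[O-]S(=O)(=O)OO
Why: Shi asymmetric epoxidation through the spiro dioxirane transition state; the D-fructose ketone gives R epoxides from R–CH=CMe2 alkenes, so its enantiomer sets C3 as S, and the primary bromide is inert.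

Step 2
Reactants: 3 methyl acetoacetate; 4 methyl propiolate
Product: 5 dimethyl 2-acetyl-3-methylidenebutanedioate
Conditions: Bu3P (10 mol %), toluene, rt
Reagents that add atoms: none
Why: Phosphine-catalysed α-addition (umpolung addition) of a 1,3-dicarbonyl C–H to a propiolate; Bu3P adds at the β-carbon, the vinylphosphonium takes the acetoacetate anion at the α-carbon and releases the phosphine, which delivers C12, C13, C14, C17, the ester carbon and =CH2 in one step with no lasting stereocentre.

Step 3
Reactants: 5 dimethyl 2-acetyl-3-methylidenebutanedioate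
Product: 6 dimethyl (E)-2-methylidene-3-[1-(triflyloxy)ethylidene]butanedioate
Conditions: Tf2O, aq. Me4NOH, toluene, 5 °C
Reagents that add atoms: triflic anhydride, O=S(=O)(OS(=O)(=O)C(F)(F)F)C(F)(F)F
Why: Stereoselective O-triflation of a β-keto ester; the non-chelated Me4N enolate holds its oxygen anti to the ester carbonyl, so TfO ends trans to CO2Me and cis to the acrylate arm, which is the geometry needed in steps 11 and 12.

Step 4
Reactants: 7 (S)-epichlorohydrin; 8 isopropenylmagnesium bromide
Product: 10 (S)-2-(2-methylprop-2-enyl)oxirane, via chlorohydrin 9 (not isolated)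
Conditions: CuI (10 mol %), THF, −40 °C; then powdered NaOH, rt
Reagents that add atoms: none
Why: Copper-catalysed Grignard opening at the terminal epoxide carbon followed by Williamson closure onto CH2Cl; the stereocentre (future C6) is never touched and stays S.

Step 5
Reactants: 10 (S)-2-(2-methylprop-2-enyl)oxirane; 11 (phenylthio)acetic acid
Product: 13 (5S)-5-(2-methylprop-2-enyl)-3-(phenylthio)oxolan-2-one, via hydroxy acid 12 (not isolated)
Conditions: LDA (2.1 equiv), THF, 0 °C, then 10, rt; aq. HCl; PPTS (cat.), toluene, 60 °C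
Reagents that add atoms: none
Why: The carboxylic acid dianion opens the epoxide by SN2 at CH2 and the γ-hydroxy acid lactonises; C6 is untouched and the C10 epimers are of no consequence.

Step 6
Reactants: 13 (5S)-5-(2-methylprop-2-enyl)-3-(phenylthio)oxolan-2-one; 2 (S)-3-(2-bromoethyl)-2,2-dimethyloxirane
Product: 14 α-alkylated phenylthio lactone
Conditions: LDA (1.1 equiv), THF–DMPU, −78 °C; 2, Bu4NI (cat.), −78 °C to rt
Reagents that add atoms: none
Why: Alkylation of the sulfur-stabilised lactone enolate with a primary halide forms C1–C10; the trisubstituted epoxide survives, and the new quaternary centre is erased in step 7.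

Step 7
Reactants: 14 α-alkylated phenylthio lactone
Product: 16 epoxy butenolide, via sulfoxide 15 (not isolated)
Conditions: mCPBA (1.0 equiv), CH2Cl2, −78 to 0 °C; then CaCO3, toluene, 110 °C
Reagents that add atoms: mCPBA, O=C(OO)c1cccc(Cl)c1 (its oxygen is held only by 15)
Why: Sulfide oxidation outpaces alkene epoxidation at low temperature, and thermal sulfoxide syn-elimination gives the conjugated endocyclic butenolide under neutral conditions, so the acidic C6–H is not epimerised.

Step 8
Reactants: 16 epoxy butenolide; 17 acrolein diethyl acetal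
Product: 18 epoxy polyene acetal
Conditions: second-generation Hoveyda–Grubbs catalyst (5 mol %), 17 (5 equiv), CH2Cl2, 40 °C
Reagents that add atoms: none
Why: Cross metathesis of the only reactive (1,1-disubstituted) alkene with an allylic acetal adds C9 and C11; the butenolide alkene is inert, and the E/Z ratio does not matter because C8 and C9 become sp2 again in step 12 (E drawn).

Step 9
Reactants: 18 epoxy polyene acetal
Product: 20 tricyclic hydroxy acetal, via silyl ether 19 (not isolated)
Conditions: Cp2TiCl2 (20 mol %), Mn (8 equiv), Me3SiCl (4 equiv), 2,4,6-collidine (7 equiv), THF, 0.005 M, 18 added over 6 h, rt; then Bu4NF, AcOH, THF, 0 °C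
Reagents that add atoms: chlorotrimethylsilane, C[Si](C)(C)Cl (its silyl group is held only by 19)
Why: Proposed new method: Cp2TiCl (trivalent titanium) opens the epoxide to the tertiary C4 radical as in known titanocene epoxypolyene cyclisations, this nucleophilic radical adds 6-endo to the butenolide β-carbon C5 anti to the C6 side chain, the electrophilic C10 lactone radical adds 6-endo to the electron-rich C8=C9 alkene on the only face the C6 tether can reach, and the C8 radical ends as the exocyclic alkene, so C6 sets C5 and C10, C11 sits equatorial on C9, and the C3–O bond carried from the (S)-epoxide ends axial; the titanium concentration is kept low so that the C10 radical cyclises before it is reduced, and the closest known type is the polarity-alternating radical polyene cascade.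

Step 10
Reactants: 20 tricyclic hydroxy acetal
Product: 22 tricyclic acetoxy aldehyde, via acetoxy acetal 21 (not isolated)
Conditions: Ac2O, DMAP, pyridine, 40 °C; then 1 M HCl, THF, 0 °C
Reagents that add atoms: acetic anhydride, CC(=O)OC(C)=O; water, O
Why: DMAP-catalysed acylation of the hindered axial alcohol is run while the aldehyde is still masked, then mild acetal hydrolysis follows; no stereocentre is changed, and epimerisation at C9 would be harmless.

Step 11
Reactants: 22 tricyclic acetoxy aldehyde; 6 dimethyl (E)-2-methylidene-3-[1-(triflyloxy)ethylidene]butanedioate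
Product: 24 tricyclic dihydropyranone, via hydroxy diester 23 (not isolated)
Conditions: CrCl2 (6 equiv), NiCl2 (2 mol %), DMF, rt; work-up; CSA (cat.), toluene, 50 °C
Reagents that add atoms: none
Why: The Nozaki–Hiyama–Kishi coupling adds the alkenylchromium only to the aldehyde (lactone, acetate and acrylate are tolerated) with retention of alkene geometry, so O11 lies cis to the acrylate arm and lactonises on C17 alone, which differentiates the two methyl esters; both C11 epimers are used because C11 ionises in step 12.

Step 12
Reactants: 24 tricyclic dihydropyranone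
Product: 27 tetracyclic acrylic acid, via tetrasubstituted alkene 25 (not isolated), via allylic γ-lactone 26 (not isolated)
Conditions: TfOH (1.2 equiv), CH2Cl2–(CF3)2CHOH 4:1, −40 to 0 °C until 24 and 25 are consumed; then Et3SiH (3 equiv), −40 °C; pH 4 buffer
Reagents that add atoms: none
Why: Proposed new method: TfOH moves the exocyclic alkene into the Δ8(9) position (25), the now doubly allylic C11–O bond ionises to the C8–C14 pentadienyl cation, and conrotatory 4π closure (Nazarov type; closest known are dehydrative Nazarov cyclisations of bis-allylic alcohols) joins C14 to the β face of C8 away from the C19–O6 bridge, with 8-Me and the acrylate arm both inside and hence trans, which sets C8 and C14; the freed C17 acid caps the allyl cation at the less hindered C12 from the β face (26), and Et3SiH then reduces this tertiary allylic lactone (ionic hydrogenation) from the open α face at C12 to leave the Δ9(11) alkene, 12-Hα and the free acid.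

Step 13
Reactants: 27 tetracyclic acrylic acid
Product: 29 target, via selenolactone 28 (not isolated)
Conditions: N-(phenylseleno)phthalimide (1.2 equiv), CSA (10 mol %), CH2Cl2, −20 °C to rt; then 30 % H2O2, pyridine, THF, 0 °C to rt
Reagents that add atoms: N-(phenylseleno)phthalimide, O=C1c2ccccc2C(=O)N1[Se]c1ccccc1 (its PhSe group is held only by 28)
Why: Phenylselenolactonisation is an anti, Markovnikov addition, so the β-tethered C17 acid bonds to the tertiary C9 (which sets C9) while PhSe takes the α face of C11, and selenoxide syn-elimination can use only the α-hydrogen on C12, which gives the C11=C12 alkene without any allyl cation that could return to the C12 lactone.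

**Compound list**
1 | 5-bromo-2-methylpent-2-ene | CC(C)=CCCBr | starting material
2 | (S)-3-(2-bromoethyl)-2,2-dimethyloxirane | BrCC[C@@H]1OC1(C)C | intermediate
3 | methyl acetoacetate | CC(=O)CC(=O)OC | starting material
4 | methyl propiolate | C#CC(=O)OC | starting material
5 | dimethyl 2-acetyl-3-methylidenebutanedioate (racemic, enolisable) | CC(=O)C(C(=O)OC)C(=C)C(=O)OC | intermediate
6 | dimethyl (E)-2-methylidene-3-[1-(triflyloxy)ethylidene]butanedioate (TfO trans to CO2Me, cis to the acrylate arm) | C/C(OS(=O)(=O)C(F)(F)F)=C(\C(=O)OC)C(=C)C(=O)OC | intermediate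
7 | (S)-epichlorohydrin | ClC[C@@H]1CO1 | starting material
8 | isopropenylmagnesium bromide | C=C(C)[Mg]Br | starting material
9 | (S)-1-chloro-4-methylpent-4-en-2-ol | ClC[C@@H](O)CC(C)=C | intermediate
10 | (S)-2-(2-methylprop-2-enyl)oxirane | C=C(C)C[C@H]1CO1 | intermediate
11 | (phenylthio)acetic acid | OC(=O)CSc1ccccc1 | starting material
12 | (4S)-4-hydroxy-6-methyl-2-(phenylthio)hept-6-enoic acid (C2 epimers) | C=C(C)C[C@H](O)CC(Sc1ccccc1)C(=O)O | intermediate
13 | (5S)-5-(2-methylprop-2-enyl)-3-(phenylthio)oxolan-2-one (C3 epimers) | C=C(C)C[C@H]1CC(Sc2ccccc2)C(=O)O1 | intermediate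
14 | (5S)-3-{2-[(2S)-3,3-dimethyloxiran-2-yl]ethyl}-5-(2-methylprop-2-enyl)-3-(phenylthio)oxolan-2-one (C3 epimers) | C=C(C)C[C@H]1CC(CC[C@@H]2OC2(C)C)(Sc2ccccc2)C(=O)O1 | intermediate
15 | phenyl sulfoxide of 14 | C=C(C)C[C@H]1CC(CC[C@@H]2OC2(C)C)(S(=O)c2ccccc2)C(=O)O1 | intermediate
16 | (5S)-3-{2-[(2S)-3,3-dimethyloxiran-2-yl]ethyl}-5-(2-methylprop-2-enyl)furan-2(5H)-one | CC1(C)O[C@H]1CCC1=C[C@H](CC(C)=C)OC1=O | intermediate
17 | acrolein diethyl acetal (3,3-diethoxyprop-1-ene) | C=CC(OCC)OCC | starting material
18 | (5S)-5-[(2E)-4,4-diethoxy-2-methylbut-2-enyl]-3-{2-[(2S)-3,3-dimethyloxiran-2-yl]ethyl}furan-2(5H)-one | CC1(C)O[C@H]1CCC1=C[C@H](C/C(C)=C/C(OCC)OCC)OC1=O | intermediate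
19 | 3-O-trimethylsilyl ether of 20 | C=C1C[C@@H]2OC(=O)[C@]3(CC[C@H](O[Si](C)(C)C)C(C)(C)[C@@H]23)[C@@H]1C(OCC)OCC | intermediate
20 | trans-decalin (rings A, B) bridged by the C19(=O)–O6 γ-lactone; axial (3S)-OH, 4,4-Me2, 8-exomethylene, equatorial CH(OEt)2 on C9; C3, C5, C6, C10 as in 29, 9-H on the face of the later C9–O bond | C=C1C[C@@H]2OC(=O)[C@]3(CC[C@H](O)C(C)(C)[C@@H]23)[C@@H]1C(OCC)OCC | intermediate
21 | 3-O-acetate of 20 | C=C1C[C@@H]2OC(=O)[C@]3(CC[C@H](OC(C)=O)C(C)(C)[C@@H]23)[C@@H]1C(OCC)OCC | intermediate
22 | aldehyde from 21 (C11 = CHO on C9) | C=C1C[C@@H]2OC(=O)[C@]3(CC[C@H](OC(C)=O)C(C)(C)[C@@H]23)[C@@H]1C=O | intermediate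
23 | C11 carbinol (epimers) bearing C12(Me)=C14(CO2Me)–C13(=CH2)CO2Me, with C11 trans to the C14 ester | C=C1C[C@@H]2OC(=O)[C@]3(CC[C@H](OC(C)=O)C(C)(C)[C@@H]23)[C@@H]1C(O)/C(C)=C(/C(=O)OC)C(=C)C(=O)OC | intermediate
24 | 6-substituted 4-methoxycarbonyl-5-methyl-3-methylidene-3,6-dihydropyran-2-one (O11–C17 lactone, C11 epimers) on C9 of the tricycle | C=C1C[C@@H]2OC(=O)[C@]3(CC[C@H](OC(C)=O)C(C)(C)[C@@H]23)[C@@H]1C1OC(=O)C(=C)C(C(=O)OC)=C1C | intermediate
25 | Δ8(9) isomer of 24 | CC1=C(C4OC(=O)C(=C)C(C(=O)OC)=C4C)[C@@]2(CC[C@H](OC(C)=O)C(C)(C)[C@H]2[C@H](C1)O3)C3=O | intermediate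
26 | ring C closed (C8, C14 as in 29); Δ9(11) alkene; α-methylene-γ-lactone from C17 to O on C12 (O β, Me α) | C=C1C(=O)O[C@]2(C)C=C3[C@@]4(CC[C@H](OC(C)=O)C(C)(C)[C@H]4[C@H](C[C@]3(C)[C@]12C(=O)OC)O5)C5=O | intermediate
27 | Δ9(11) cyclopentene with 12-Hα/12-Meβ; C14 bears CO2Me (α) and C(=CH2)CO2H (β) | C=C(C(=O)O)[C@]1(C(=O)OC)[C@H](C)C=C2[C@@]3(CC[C@H](OC(C)=O)C(C)(C)[C@H]3[C@H](C[C@]12C)O4)C4=O | intermediate
28 | 11α-phenylseleno-11,12-dihydro-29 (12-Hα) | C=C1C(=O)O[C@@]23[C@H]([Se]c4ccccc4)[C@@H](C)[C@]1(C(=O)OC)[C@@]2(C)C[C@@H]1OC(=O)[C@]32CC[C@H](OC(C)=O)C(C)(C)[C@@H]12 | intermediate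
29 | target (3S,5R,6S,8R,9S,10S,14S) | C=C1C(=O)O[C@@]23C=C(C)[C@]1(C(=O)OC)[C@@]2(C)C[C@@H]1OC(=O)[C@]32CC[C@H](OC(C)=O)C(C)(C)[C@@H]12 | target

**Step count**
Total step count: 13.
Longest linear sequence: 10 steps (steps 4–13, from 7).

**The three steps most likely to fail**

Step 9. The C10 radical may be reduced to the titanium enolate before ring B closes. The fallback sets out from 18 and comes back at 20.
- Let the reduction happen on purpose. Cp2TiCl2 (2.2 equiv)/Mn with collidine hydrochloride gives the monocyclised cis-fused hydroxy lactone F1.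
- LDA (2.2 equiv) and then PhSeBr give the C10 phenylselenide F2.
- Irradiation with (Bu3Sn)2 in benzene closes ring B as a reductant-free phenylseleno group-transfer radical cyclisation and gives the C8 selenide F3.
- H2O2 eliminates the selenoxide to give 20. Any alkene isomers are levelled in step 12.

Step 11. A tetrasubstituted alkenylchromium must add to a hindered α-branched aldehyde. The fallback sets out from 16 and comes back at 24, with the fragments joined before the cyclisation.
- Cross metathesis of 16 with crotonaldehyde gives the unhindered enal F4.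
- CrCl2/NiCl2 coupling with 6 followed by lactonisation gives the polyene dihydropyranone F5.
- The titanocene cyclisation of step 9, run at higher dilution to spare the acrylate, gives the tricyclic alcohol F6.
- Ac2O/pyridine then gives 24.

Step 12. The crowded 4π closure is followed by hydride capture, where over-reduction or attack at C9 is possible. The fallback sets out from 26 and comes back at 27.
- Stop after the acid stage and isolate 26.
- Replace the cationic reduction by π-allyl hydrogenolysis with zerovalent palladium (Pd(PPh3)4, HCO2H, Et3N, THF).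
- The metal ionises the lactone from the α face and hands its hydride to C12 from that same face, so no free cation or strong acid meets the product.
- This fallback makes no new compound (entry F0).

**Further compounds**
F1 | step 9 | monocyclised cis-fused hydroxy lactone (ring A closed, 10-H, C3, C5, C6 as in 29) | CC1(C)[C@@H](O)CC[C@@H]2C(=O)O[C@@H](C/C(C)=C/C(OCC)OCC)[C@H]12
F2 | step 9 | C10 phenylselenide of F1 (C10 unassigned) | CC1(C)[C@@H](O)CCC2([Se]c3ccccc3)C(=O)O[C@@H](C/C(C)=C/C(OCC)OCC)[C@H]12
F3 | step 9 | C8 phenylselenide with ring B closed (C8 unassigned) | CC1([Se]c4ccccc4)C[C@@H]2OC(=O)[C@]3(CC[C@H](O)C(C)(C)[C@@H]23)[C@@H]1C(OCC)OCC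
F4 | step 11 | (E)-enal from 16 | CC1(C)O[C@H]1CCC1=C[C@H](C/C(C)=C/C=O)OC1=O
F5 | step 11 | polyene dihydropyranone (C11 epimers) | CC1(C)O[C@H]1CCC1=C[C@H](C/C(C)=C/C2OC(=O)C(=C)C(C(=O)OC)=C2C)OC1=O
F6 | step 11 | tricyclic alcohol (3-deacetyl 24) | C=C1C[C@@H]2OC(=O)[C@]3(CC[C@H](O)C(C)(C)[C@@H]23)[C@@H]1C1OC(=O)C(=C)C(C(=O)OC)=C1C
F0 | step 12 | none | none
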